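**Plan**

- Retrosynthesis: the two cinnamoyl ester C–O bonds (O3, O4) and the C1-carboxyl/O5 pair (masked as a 1,5-lactone) are cut last. The tertiary C1–O bond is traced back to the C1=C2 alkene of a 4-O-protected shikimate. The carbocycle is then cut at C3–C4 and C5–C6 into a four-carbon and a two-carbon piece.
- Enabling feature: in the cyclohexane ring the carboxyl-bearing C1 lies next to the unsubstituted C6 and 1,4 to the oxygen-bearing C4, and C3, C4, C5 are three contiguous carbinol carbons. Hence C6=C1(CO2Et)–C2=C3(OAc) is an acceptor diene and (E)-RO–C4H=C5H–B(pin) a donor alkene of matching polarity, with boron standing in for the C5 oxygen.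
- Forward order: diene (step 1) and chiral boryl enol ether (steps 2–3) are joined in one [4+2] event (step 4, the only ring-forming C–C step). Then follow C–B oxidation, hydroxyl-directed epoxidation and reductive opening (C1–OH), a temporary lactone, acylation at O3, release and acylation of O4, and acid hydrolysis.
- Stereochemistry: absolute configuration from the (S)-1-arylethyl ether on O4 (auxiliary and O4 protecting group in one); 4,5-trans from the E alkene plus stereoretentive C–B oxidation; 3,4-cis from the endo alkoxy group and the E dienyl acetate; C1 from the epoxidation directed by the C3 hydroxyl.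

Key step: step 4

Remark: quinic acid numbering is used throughout (C1 carboxylated carbinol, C3 caffeoyloxy, C4 p-coumaroyloxy, C5 free hydroxyl). TIPE = (1S)-1-[2,4,6-tri(propan-2-yl)phenyl]ethyl.
Assumption: ethyl (2E)-2-methyl-4-oxobut-2-enoate (1) is taken as a purchasable building block.
Assumption: the (S)-alcohol 3 is drawn because the conformational model given in step 4 predicts the (3R,4S,5R) adduct; should the sense prove opposite, the equally available (R)-alcohol is used.

**Route**

Step 1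
Reactants: 1 ethyl (2E)-2-methyl-4-oxobut-2-enoate
Product: 2 ethyl (3E)-4-(acetyloxy)-2-methylidenebut-3-enoate
Conditions: Ac2O, Et3N, DMAP (cat.), CH2Cl2, 0 °C to rt; used at once
Reagents that add atoms: acetic anhydride, CC(=O)OC(C)=O
Why: γ-deprotonation of the enal at the C2 methyl group and O-acetylation of the dienolate (enol ester formation) should give the conjugated dienyl acetate, E from the s-trans enal, and any Z isomer cannot reach the s-cis geometry and is inert later; no stereocentre is formed.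

Step 2
Reactants: 3 (1S)-1-[2,4,6-tri(propan-2-yl)phenyl]ethan-1-ol; 4 trichloroethene
Product: 6 2-[(1S)-1-(ethynyloxy)ethyl]-1,3,5-tri(propan-2-yl)benzene, via dichlorovinyl ether 5 (not isolated)
Conditions: KH, THF, 0 °C to rt, then 4; n-BuLi (2.5 equiv), −78 to −40 °C; MeOH quench
Reagents that add atoms: none
Why: addition–elimination of the potassium alkoxide to dichloroethyne formed in situ gives the dichlorovinyl ether, and dehydrochlorination, chlorine–lithium exchange and protonation then give the alkynyl ether (alkoxyalkyne synthesis from trichloroethene); the carbinol stereocentre is not touched.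

Step 3
Reactants: 6 2-[(1S)-1-(ethynyloxy)ethyl]-1,3,5-tri(propan-2-yl)benzene
Product: 7 4,4,5,5-tetramethyl-2-[(E)-2-(TIPE-oxy)ethenyl]-1,3,2-dioxaborolane
Conditions: pinacolborane, Cp2Zr(H)Cl (5 mol %), Et3N (10 mol %), CH2Cl2, rt
Reagents that add atoms: pinacolborane, CC1(C)OBOC1(C)C
Why: catalysed syn-hydroboration of the terminal alkoxyalkyne places boron on the terminal carbon and should give only the (E)-alkenylboronate (alkyne hydroboration).

Step 4
Reactants: 2 ethyl (3E)-4-(acetyloxy)-2-methylidenebut-3-enoate; 7 4,4,5,5-tetramethyl-2-[(E)-2-(TIPE-oxy)ethenyl]-1,3,2-dioxaborolane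
Product: 8 ethyl (3R,4S,5R)-3-(acetyloxy)-5-(4,4,5,5-tetramethyl-1,3,2-dioxaborolan-2-yl)-4-(TIPE-oxy)cyclohex-1-ene-1-carboxylate (3,4-cis, 4,5-trans)
Conditions: toluene, 100–110 °C, sealed tube, BHT (cat.), 2 (3 equiv) added in portions
Reagents that add atoms: none
Why: Proposed new method: an inverse-electron-demand, concerted but asynchronous Diels–Alder reaction in which the nucleophilic, boron-bearing C5 of enol ether 7 (β to the ether oxygen) bonds first to the acrylate-type terminus C6 of the acceptor diene 2 while the oxygen-bearing C4 closes onto the acetoxy-bearing terminus C3; the closest known reaction types are the inverse-demand cycloadditions of 2-alkoxycarbonyl- and 2-sulfonyl-1,3-dienes with enol ethers and the use of alkenylboronic esters as dienophiles. The cyclohexene ring closes in the suprafacial–suprafacial [4+2] mode, so the E geometry of 7 becomes the trans C4–O/C5–B relation (the future trans-4,5-diol) and the E geometry of the dienyl acetate puts the C3 acetate cis to the endo substituent. The ether oxygen is expected to sit endo (the usual preference of enol ethers toward acceptor dienes, reinforced by the bulky pinacol boronate going exo), which gives the 3,4-cis relation. The absolute configuration of C3, C4 and C5 is set by the (S)-1-arylethyl ether: with its carbinol C–H in the plane of the enol ether, the triisopropylphenyl ring blocks one face and the diene adds to the other, and the minor facial isomer is a separable diastereomer. Regiochemistry follows from matched polarity, since the carboxyl at C1 makes C6 the electrophilic terminus and places the donor-bearing C4 para to C1 and ortho to the C3 oxygen. The step needs the cross-reaction to beat dimerisation of 2 through its own acrylate unit, which the excess and portionwise addition of 2 and the lowered diene HOMO (acetate instead of silyl ether) are meant to secure.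

Step 5
Reactants: 8 ethyl (3R,4S,5R)-3-(acetyloxy)-5-(pinacolboryl)-4-(TIPE-oxy)cyclohex-1-ene-1-carboxylate
Product: 10 ethyl 4-O-TIPE-(−)-shikimate [ethyl (3R,4S,5R)-3,5-dihydroxy-4-(TIPE-oxy)cyclohex-1-ene-1-carboxylate], via hydroxy acetate 9 (not isolated)
Conditions: NaBO3·4H2O, THF/H2O, rt; then K2CO3 (cat.), EtOH, rt
Reagents that add atoms: sodium perborate tetrahydrate, [Na+].[Na+].O[B-]1(O)OO[B-](O)(O)OO1
Why: perborate oxidation of the secondary alkylboronate proceeds by 1,2-migration with retention, so the C5 hydroxyl stays trans to O4 (organoborane oxidation), and mild ethanolysis (transesterification) then removes the allylic acetate without touching the conjugated ethyl ester.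

Step 6
Reactants: 10 ethyl 4-O-TIPE-(−)-shikimate
Product: 11 ethyl (3S,4S,5R)-1,2-epoxy-3,5-dihydroxy-4-(TIPE-oxy)cyclohexane-1-carboxylate, epoxide oxygen on the face of the C3 hydroxyl
Conditions: m-CPBA, NaHCO3, ClCH2CH2Cl, 50 °C, BHT (cat.)
Reagents that add atoms: 3-chloroperoxybenzoic acid, OOC(=O)c1cccc(Cl)c1
Why: hydrogen bonding of the peracid to the pseudoaxial allylic C3 hydroxyl should deliver oxygen to the same face of the C1=C2 alkene (hydroxyl-directed Prilezhaev epoxidation), which sets the C1–O bond cis to O3 as in quinic acid.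

Step 7
Reactants: 11 ethyl (3S,4S,5R)-1,2-epoxy-3,5-dihydroxy-4-(TIPE-oxy)cyclohexane-1-carboxylate
Product: 13 ethyl 4-O-TIPE-(−)-quinate, via iodohydrin 12 (not isolated)
Conditions: MgI2, Et2O/toluene, −40 to 0 °C; then Bu3SnH, AIBN (cat.), 80 °C
Reagents that add atoms: none
Why: iodide opens the glycidic ester at the β-carbon C2 (SN2, trans-diaxial, C1 being quaternary and α to the carbonyl) and tin hydride then removes the iodine (halohydrin formation followed by radical dehalogenation), so the C1 tertiary alcohol keeps the configuration set in step 6.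

Step 8
Reactants: 13 ethyl 4-O-TIPE-(−)-quinate
Product: 14 4-O-TIPE-(−)-quinic acid 1,5-lactone
Conditions: 1,5,7-triazabicyclo[4.4.0]dec-5-ene (10 mol %), toluene, 70 °C, 4 Å molecular sieves
Reagents that add atoms: none
Why: base-catalysed intramolecular transesterification between the C1 ester and the cis C5 hydroxyl closes the γ-lactone (lactonisation), driven by removal of ethanol, and masks the carboxyl and O5 in one temporary ring.

Step 9
Reactants: 15 caffeic acid
Product: 16 (2E)-3-[3,4-bis(acetyloxy)phenyl]prop-2-enoic acid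
Conditions: Ac2O, pyridine, rt; aqueous work-up
Reagents that add atoms: acetic anhydride, CC(=O)OC(C)=O
Why: phenol acetylation (nucleophilic acyl substitution) protects both catechol hydroxyls, and the mixed anhydride at the carboxyl is hydrolysed on work-up.

Step 10
Reactants: 16 (2E)-3-[3,4-bis(acetyloxy)phenyl]prop-2-enoic acid
Product: 17 (2E)-3-[3,4-bis(acetyloxy)phenyl]prop-2-enoyl chloride
Conditions: (COCl)2, DMF (cat.), CH2Cl2, 0 °C to rt
Reagents that add atoms: oxalyl chloride, O=C(Cl)C(=O)Cl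
Why: chloroiminium-catalysed conversion of the acid into the acid chloride (acyl chloride formation) leaves the E alkene and the aryl acetates untouched.

Step 11
Reactants: 14 4-O-TIPE-(−)-quinic acid 1,5-lactone; 17 (2E)-3-[3,4-bis(acetyloxy)phenyl]prop-2-enoyl chloride
Product: 18 3-O-(3,4-di-O-acetylcaffeoyl)-4-O-TIPE-(−)-quinic acid 1,5-lactone
Conditions: pyridine, CH2Cl2, −20 to 0 °C
Reagents that add atoms: none
Why: in the lactone the equatorial C3 hydroxyl is the only secondary alcohol (O4 etherified, O5 lactonised, the C1 hydroxyl tertiary and next to a carbonyl), so esterification with the acid chloride should occur at O3 (nucleophilic acyl substitution).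

Step 12
Reactants: 18 3-O-(3,4-di-O-acetylcaffeoyl)-4-O-TIPE-(−)-quinic acid 1,5-lactone
Product: 19 3-O-(3,4-di-O-acetylcaffeoyl)-(−)-quinic acid 1,5-lactone
Conditions: CF3CO2H, Et3SiH, CH2Cl2, 0 °C
Reagents that add atoms: none
Why: the hindered, electron-rich benzylic ether ionises in acid (SN1 ether cleavage) and the cation is reduced by the silane, which frees the C4 hydroxyl while lactone, esters and aryl acetates are stable to anhydrous acid.

Step 13
Reactants: 20 p-coumaric acid
Product: 21 (2E)-3-[4-(acetyloxy)phenyl]prop-2-enoic acid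
Conditions: Ac2O, pyridine, rt; aqueous work-up
Reagents that add atoms: acetic anhydride, CC(=O)OC(C)=O
Why: phenol acetylation (nucleophilic acyl substitution) as in step 9.

Step 14
Reactants: 21 (2E)-3-[4-(acetyloxy)phenyl]prop-2-enoic acid
Product: 22 (2E)-3-[4-(acetyloxy)phenyl]prop-2-enoyl chloride
Conditions: (COCl)2, DMF (cat.), CH2Cl2, 0 °C to rt
Reagents that add atoms: oxalyl chloride, O=C(Cl)C(=O)Cl
Why: acyl chloride formation as in step 10.

Step 15
Reactants: 19 3-O-(3,4-di-O-acetylcaffeoyl)-(−)-quinic acid 1,5-lactone; 22 (2E)-3-[4-(acetyloxy)phenyl]prop-2-enoyl chloride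
Product: 23 3-O-(3,4-di-O-acetylcaffeoyl)-4-O-(4-O-acetyl-p-coumaroyl)-(−)-quinic acid 1,5-lactone
Conditions: pyridine, DMAP (0.1 equiv), CH2Cl2, −10 °C to rt
Reagents that add atoms: none
Why: the axial C4 hydroxyl is now the only secondary alcohol and should be esterified in preference to the tertiary C1 hydroxyl (DMAP-catalysed acylation), low temperature limiting acyl migration from O3 to O4.

Step 16
Reactants: 23 3-O-(3,4-di-O-acetylcaffeoyl)-4-O-(4-O-acetyl-p-coumaroyl)-(−)-quinic acid 1,5-lactone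
Product: 24 3-O-caffeoyl-4-O-p-coumaroyl-(−)-quinic acid (CNP0077575.1)
Conditions: 1 M HCl (aq)/THF, rt, several days
Reagents that add atoms: water, O
Why: aqueous acid should hydrolyse the γ-lactone and the three phenolic acetates (acid-catalysed ester hydrolysis) faster than the two cinnamate esters of secondary alcohols, and acidic conditions suppress acyl migration, so all four stereocentres are carried through unchanged.

**Compound list**

1 | ethyl (2E)-2-methyl-4-oxobut-2-enoate | CCOC(=O)/C(C)=C/C=O | starting material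
2 | ethyl (3E)-4-(acetyloxy)-2-methylidenebut-3-enoate | CCOC(=O)C(=C)/C=C/OC(C)=O | intermediate
3 | (1S)-1-[2,4,6-tri(propan-2-yl)phenyl]ethan-1-ol | C[C@H](O)c1c(C(C)C)cc(C(C)C)cc1C(C)C | starting material
4 | trichloroethene | ClC=C(Cl)Cl | starting material
5 | 2-[(1S)-1-{[(E)-1,2-dichloroethenyl]oxy}ethyl]-1,3,5-tri(propan-2-yl)benzene | Cl/C=C(/Cl)O[C@@H](C)c1c(C(C)C)cc(C(C)C)cc1C(C)C | intermediate
6 | 2-[(1S)-1-(ethynyloxy)ethyl]-1,3,5-tri(propan-2-yl)benzene | C#CO[C@@H](C)c1c(C(C)C)cc(C(C)C)cc1C(C)C | intermediate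
7 | 4,4,5,5-tetramethyl-2-[(E)-2-{(1S)-1-[2,4,6-tri(propan-2-yl)phenyl]ethoxy}ethenyl]-1,3,2-dioxaborolane | CC1(C)OB(/C=C/O[C@@H](C)c2c(C(C)C)cc(C(C)C)cc2C(C)C)OC1(C)C | intermediate
8 | ethyl (3R,4S,5R)-3-(acetyloxy)-5-(4,4,5,5-tetramethyl-1,3,2-dioxaborolan-2-yl)-4-(TIPE-oxy)cyclohex-1-ene-1-carboxylate | C[C@H](O[C@H]1[C@H](B2OC(C)(C)C(C)(C)O2)CC(C(=O)OCC)=C[C@H]1OC(C)=O)c1c(C(C)C)cc(C(C)C)cc1C(C)C | intermediate
9 | ethyl 3-O-acetyl-4-O-TIPE-(−)-shikimate, (3R,4S,5R) | C[C@H](O[C@H]1[C@H](O)CC(C(=O)OCC)=C[C@H]1OC(C)=O)c1c(C(C)C)cc(C(C)C)cc1C(C)C | intermediate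
10 | ethyl 4-O-TIPE-(−)-shikimate, (3R,4S,5R) | C[C@H](O[C@H]1[C@H](O)CC(C(=O)OCC)=C[C@H]1O)c1c(C(C)C)cc(C(C)C)cc1C(C)C | intermediate
11 | ethyl (3S,4S,5R)-1,2-epoxy-3,5-dihydroxy-4-(TIPE-oxy)cyclohexane-1-carboxylate, epoxide cis to the C3 hydroxyl | C[C@H](O[C@H]1[C@H](O)C[C@@]2(C(=O)OCC)O[C@H]2[C@H]1O)c1c(C(C)C)cc(C(C)C)cc1C(C)C | intermediate
12 | ethyl 2-iodo-4-O-TIPE-(−)-quinate, iodine at C2 trans to the C1 and C3 hydroxyls | C[C@H](O[C@H]1[C@H](O)C[C@](O)(C(=O)OCC)[C@H](I)[C@H]1O)c1c(C(C)C)cc(C(C)C)cc1C(C)C | intermediate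
13 | ethyl 4-O-TIPE-(−)-quinate | C[C@H](O[C@H]1[C@H](O)C[C@](O)(C(=O)OCC)C[C@H]1O)c1c(C(C)C)cc(C(C)C)cc1C(C)C | intermediate
14 | 4-O-TIPE-(−)-quinic acid 1,5-lactone | C[C@H](O[C@H]1[C@H]2C[C@](O)(C(=O)O2)C[C@H]1O)c1c(C(C)C)cc(C(C)C)cc1C(C)C | intermediate
15 | caffeic acid, (2E)-3-(3,4-dihydroxyphenyl)prop-2-enoic acid | OC(=O)/C=C/c1ccc(O)c(O)c1 | starting material
16 | (2E)-3-[3,4-bis(acetyloxy)phenyl]prop-2-enoic acid | CC(=O)Oc1ccc(/C=C/C(=O)O)cc1OC(C)=O | intermediate
17 | (2E)-3-[3,4-bis(acetyloxy)phenyl]prop-2-enoyl chloride | CC(=O)Oc1ccc(/C=C/C(=O)Cl)cc1OC(C)=O | intermediate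
18 | 3-O-(3,4-di-O-acetylcaffeoyl)-4-O-TIPE-(−)-quinic acid 1,5-lactone | C[C@H](O[C@H]1[C@H]2C[C@](O)(C(=O)O2)C[C@H]1OC(=O)/C=C/c1ccc(OC(C)=O)c(OC(C)=O)c1)c1c(C(C)C)cc(C(C)C)cc1C(C)C | intermediate
19 | 3-O-(3,4-di-O-acetylcaffeoyl)-(−)-quinic acid 1,5-lactone | O[C@H]1[C@H]2C[C@](O)(C(=O)O2)C[C@H]1OC(=O)/C=C/c1ccc(OC(C)=O)c(OC(C)=O)c1 | intermediate
20 | p-coumaric acid, (2E)-3-(4-hydroxyphenyl)prop-2-enoic acid | OC(=O)/C=C/c1ccc(O)cc1 | starting material
21 | (2E)-3-[4-(acetyloxy)phenyl]prop-2-enoic acid | CC(=O)Oc1ccc(/C=C/C(=O)O)cc1 | intermediate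
22 | (2E)-3-[4-(acetyloxy)phenyl]prop-2-enoyl chloride | CC(=O)Oc1ccc(/C=C/C(=O)Cl)cc1 | intermediate
23 | 3-O-(3,4-di-O-acetylcaffeoyl)-4-O-(4-O-acetyl-p-coumaroyl)-(−)-quinic acid 1,5-lactone | CC(=O)Oc1ccc(/C=C/C(=O)O[C@H]2[C@H]3C[C@](O)(C(=O)O3)C[C@H]2OC(=O)/C=C/c2ccc(OC(C)=O)c(OC(C)=O)c2)cc1 | intermediate
24 | 3-O-caffeoyl-4-O-p-coumaroyl-(−)-quinic acid (hydroxyls at C1, C3 and C4 oxygens on one ring face, C5 hydroxyl and carboxyl on the other) | O=C(/C=C/c1ccc(O)cc1)O[C@H]1[C@H](O)C[C@](O)(C(=O)O)C[C@H]1OC(=O)/C=C/c1ccc(O)c(O)c1 | target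

**Step count and risks**

Total step count: 16. Longest linear sequence: 11 steps (steps 2, 3, 4, 5, 6, 7, 8, 11, 12, 15, 16).

Steps most likely to fail:

1. Step 4 (bears the label). The acceptor diene may dimerise through its own acrylate unit faster than it is intercepted by 7, and exo approach or weak facial discrimination would erode the 3,4-cis relation and the diastereomeric purity. The fallback uses known chemistry, sets out from 2 and returns at 19. Thermal Diels–Alder reaction of 2 with commercial (E)-1,2-bis(4,4,5,5-tetramethyl-1,3,2-dioxaborolan-2-yl)ethene (alkenylboronic esters are established dienophiles and keep their geometry) should give racemic ethyl 3-(acetyloxy)-4,5-bis(pinacolboryl)cyclohex-1-ene-1-carboxylate F1 (3,4-cis, 4,5-trans) together with its C3 epimer. Perborate oxidation and ethanolysis as in step 5, chromatographic removal of the epimer and lipase-mediated kinetic resolution (enantioselective acetylation with vinyl acetate) would give ethyl (−)-shikimate F2. Directed epoxidation as in step 6 gives ethyl 1,2-epoxy-3,4,5-trihydroxycyclohexane-1-carboxylate F3, MgI2/Bu3SnH as in step 7 gives ethyl (−)-quinate F4, and lactonisation as in step 8 gives (−)-quinic acid 1,5-lactone F5. Its equatorial C3 hydroxyl is then acylated selectively with 17 (pyridine, low temperature) to return to 19.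

2. Step 6. Peracid attack on the electron-poor enoate may be slow, and delivery from the homoallylic C5 hydroxyl or shielding by the neighbouring TIPE group may give the wrong face. The fallback sets out from 10 and returns at 14, with the epoxidation moved to the allylic alcohol oxidation level under reagent control. Reduction of the ester with i-Bu2AlH gives (3R,4S,5R)-1-(hydroxymethyl)-4-(TIPE-oxy)cyclohex-1-ene-3,5-diol F6. Sharpless asymmetric epoxidation (Ti(OiPr)4, L-(+)-diethyl tartrate, t-BuOOH; matched with the C3 hydroxyl) gives the 1,2-epoxy triol F7, epoxide cis to O3. LiAlH4 delivers hydride to the secondary C2 and gives 1-(hydroxymethyl)-4-(TIPE-oxy)cyclohexane-1,3,5-triol F8. Selective oxidation of the primary alcohol (TEMPO, PhI(OAc)2, MeCN/water) gives 4-O-TIPE-(−)-quinic acid F9, which is lactonised (carbodiimide) to 14.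

3. Step 15. The tertiary C1 hydroxyl may compete for the acid chloride, and base may move the caffeoyl group from O3 to O4 before the C4 hydroxyl is capped. The fallback sets out from 18 and returns at 23. The only free hydroxyl of 18 is blocked with 2,2,2-trichloroethyl chloroformate (pyridine, DMAP) to give 1-O-(2,2,2-trichloroethoxycarbonyl)-3-O-(3,4-di-O-acetylcaffeoyl)-4-O-TIPE-(−)-quinic acid 1,5-lactone F10. Ether cleavage as in step 12 gives the 4-hydroxy carbonate F11, which can now be acylated with excess 22 and DMAP without competition to give the 1-O-(2,2,2-trichloroethoxycarbonyl) diester lactone F12. Zn in acetic acid removes the carbonate and gives 23.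

Further compounds

F1 | step 4 | racemic ethyl 3-(acetyloxy)-4,5-bis(4,4,5,5-tetramethyl-1,3,2-dioxaborolan-2-yl)cyclohex-1-ene-1-carboxylate (3,4-cis, 4,5-trans; one enantiomer drawn) | CC1(C)OB(OC1(C)C)[C@H]2[C@H](B3OC(C)(C)C(C)(C)O3)CC(C(=O)OCC)=C[C@H]2OC(C)=O
F2 | step 4 | ethyl (−)-shikimate, ethyl (3R,4S,5R)-3,4,5-trihydroxycyclohex-1-ene-1-carboxylate | O[C@H]1[C@H](O)CC(C(=O)OCC)=C[C@H]1O
F3 | step 4 | ethyl 1,2-epoxy-3,4,5-trihydroxycyclohexane-1-carboxylate, epoxide cis to the C3 hydroxyl | O[C@H]1[C@H](O)C[C@@]2(C(=O)OCC)O[C@H]2[C@H]1O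
F4 | step 4 | ethyl (−)-quinate | O[C@H]1[C@H](O)C[C@](O)(C(=O)OCC)C[C@H]1O
F5 | step 4 | (−)-quinic acid 1,5-lactone | O[C@H]1[C@H]2C[C@](O)(C(=O)O2)C[C@H]1O
F6 | step 6 | (3R,4S,5R)-1-(hydroxymethyl)-4-(TIPE-oxy)cyclohex-1-ene-3,5-diol | C[C@H](O[C@H]1[C@H](O)CC(CO)=C[C@H]1O)c1c(C(C)C)cc(C(C)C)cc1C(C)C
F7 | step 6 | 1,2-epoxy-1-(hydroxymethyl)-4-(TIPE-oxy)cyclohexane-3,5-diol, epoxide cis to the C3 hydroxyl | C[C@H](O[C@H]1[C@H](O)C[C@@]2(CO)O[C@H]2[C@H]1O)c1c(C(C)C)cc(C(C)C)cc1C(C)C
F8 | step 6 | 1-(hydroxymethyl)-4-(TIPE-oxy)cyclohexane-1,3,5-triol, quinic acid configuration | C[C@H](O[C@H]1[C@H](O)C[C@](O)(CO)C[C@H]1O)c1c(C(C)C)cc(C(C)C)cc1C(C)C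
F9 | step 6 | 4-O-TIPE-(−)-quinic acid | C[C@H](O[C@H]1[C@H](O)C[C@](O)(C(=O)O)C[C@H]1O)c1c(C(C)C)cc(C(C)C)cc1C(C)C
F10 | step 15 | 1-O-(2,2,2-trichloroethoxycarbonyl)-3-O-(3,4-di-O-acetylcaffeoyl)-4-O-TIPE-(−)-quinic acid 1,5-lactone | C[C@H](O[C@H]1[C@H]2C[C@](OC(=O)OCC(Cl)(Cl)Cl)(C(=O)O2)C[C@H]1OC(=O)/C=C/c1ccc(OC(C)=O)c(OC(C)=O)c1)c1c(C(C)C)cc(C(C)C)cc1C(C)C
F11 | step 15 | 1-O-(2,2,2-trichloroethoxycarbonyl)-3-O-(3,4-di-O-acetylcaffeoyl)-(−)-quinic acid 1,5-lactone | O[C@H]1[C@H]2C[C@](OC(=O)OCC(Cl)(Cl)Cl)(C(=O)O2)C[C@H]1OC(=O)/C=C/c1ccc(OC(C)=O)c(OC(C)=O)c1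
F12 | step 15 | 1-O-(2,2,2-trichloroethoxycarbonyl)-3-O-(3,4-di-O-acetylcaffeoyl)-4-O-(4-O-acetyl-p-coumaroyl)-(−)-quinic acid 1,5-lactone | CC(=O)Oc1ccc(/C=C/C(=O)O[C@H]2[C@H]3C[C@](OC(=O)OCC(Cl)(Cl)Cl)(C(=O)O3)C[C@H]2OC(=O)/C=C/c2ccc(OC(C)=O)c(OC(C)=O)c2)cc1
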